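# Proposed synthesis of CNP0190193.0 (23) by twofold anodic C–H/O–H closure of both pyranone rings

## The problem

The target 23 is an unsymmetrical biflavonol: a 7-O-methylquercetin unit (unit 1) and a 3'-O-methylquercetin unit (unit 2), joined by a diaryl ether oxygen between C4' of ring B of unit 1 and C4' of ring B of unit 2. It has no stereocentre, so the difficulty is connectivity and telling nine oxygen functions apart: two methyl ethers (O7 of unit 1, O3' of unit 2), the bridging ether, and six free hydroxyls (O3, O5, O3' of unit 1; O3, O5, O7 of unit 2). The two rings B are nearly alike, so the diaryl ether must be made regiospecifically and each ring B must be matched with its own ring A. The free polyphenol, with two 3-hydroxy-4-pyranone units, is oxidised easily in base and is poorly soluble, so it should appear only in the last step under neutral conditions. Before that, aryl benzyl ethers and the diaryl ether tolerate base, organolithium reagents and mild oxidants, but not strong acids. The feature that invites a new key step is that in each unit the bond O1–C8a joins the enol oxygen of a 1,3-dicarbonyl array (O1–C2=C3–C4=O) to the ring-A carbon ortho to the C4 carbonyl. In the open 1-aryl-2-alkoxy-1,3-diketone this carbon is C6 of a 2,4-dialkoxybenzoyl ring. It is the only free ortho position, since C2 carries the future O5. It bears hydrogen and is meta to both oxygen substituents, so its position is unambiguous, but it is not activated by the donors.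

## Retrosynthesis

**Deprotection.** Six O–CH2Ph bonds of the hexabenzyl ether 22 are cut to reach 23. Benzyl is used on every hydroxyl, including O5 of unit 1, because the ring-A precursor needs no symmetry (see next paragraph). O5 and O7 of unit 1 can therefore differ from the outset. The last step is then plain hydrogenolysis, and no chelation-controlled demethylation has to distinguish a 5-methyl ether from the methyl ethers at O7 and O3'. The forward reaction must only be neutral and leave the two methyl ethers and the diaryl ether alone.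

**Key disconnection.** In 22 the O1–C8a bond of each pyranone ring is cut, giving the bis(2-benzyloxy-1,3-diketone) 19. The forward closures pass through the monochromones 20 and 21.
- The neighbouring cut O1–C2 (cyclodehydration of an ortho-hydroxyaryl diketone) would need two phloroglucinol-type rings A with three differentiated oxygens each. The cut chosen needs only resorcinol-type rings and makes both heterocycles in one operation.
- The orientation of ring A must be set with care. Closure at an ortho carbon of a 3,5-dialkoxybenzoyl ring, where the new bond would lie ortho and para to the donors, gives a 6,8-dioxygenated chromone. The 5,7-pattern arises only from a 2,4-dialkoxybenzoyl ring closing at C6.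
- That carbon is meta to both alkoxy groups, so the forward reaction cannot rely on donor stabilisation. It must oxidise only the two enolates and make the enol oxygen bond to an unactivated C–H.
- The step is strengthened in two ways. Electron transfer goes through a ferrocene mediator, so the enolate radical forms in solution at a mild potential and is not oxidised further at the electrode. The 2-alkoxy group on each benzoyl ring leaves one ortho C–H only, so no site selectivity is needed.

**Unit 2 diketone.** In 19 the bond between the CH(OBn) carbon and the carbonyl on ring B of unit 2 is cut. This leads through the aldol adduct 18 to the diketone aldehyde 12 and the ketone 16, used as its lithium enolate 17. Aldol addition followed by oxidation is preferred to direct acylation of the enolate with an ester, because an aldehyde is the better electrophile for a hindered alkoxy enolate and O-acylation cannot occur. The forward aldol must tolerate the acidic diketone of unit 1, which is handled by an extra equivalent of enolate.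

**Unit 1 diketone.** The same cut in 12 leads through the aldol adduct 11 to the aldehyde alcohol 4 and the ketone 9 (enolate 10). In 4 the two rings B differ in oxidation level: ring B of unit 1 carries the aldehyde and ring B of unit 2 a hydroxymethyl group. One oxidation of 11 then makes the first diketone and unmasks the second aldehyde together.

**Diaryl ether.** In 4 the aryl–O bond on ring B of unit 1 is cut, giving 3-(benzyloxy)-4-fluorobenzaldehyde 2 and vanillyl alcohol 3. The fluoride para to the formyl group is displaced by the phenoxide (SNAr). The cut on the other side would need a fluoride on the vanillyl ring, which has no activating group at the alcohol level. Compound 2 comes from 4-fluoro-3-hydroxybenzaldehyde 1 by benzylation.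

**Ring-A ketones.** In 9 and 16 the aryl–acyl bond is cut. This gives the aryllithiums 8 and 15, from the bromides 6 and 14 (benzyl ethers of 2-bromo-5-methoxyphenol 5 and 4-bromoresorcinol 13), and the common amide 7. This places the benzyloxy group alpha to the ketone in one step and avoids a multi-step alpha-oxygenation of acetophenones.

## Roads not taken

**Alternative 1:** Ring B of unit 1 is cut at C1'–C2' and C5'–C6'. Forward, the 1-amino-3-siloxydiene A2, which carries complete unit 2 through its aryloxy substituent, adds to the nitrovinylchromone A3 of unit 1 in a [4+2] cycloaddition. Loss of dimethylamine and nitrous acid then aromatises the new ring to the silyl pentabenzyl compound A1.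
- Merits: both flavonol cores are finished before the union; the substitution pattern of the new ring follows from the polarity of diene and dienophile; each elementary event belongs to a known reaction class. That is better precedent than the chosen key step can claim.
- Weak points: A2 is a tetrasubstituted enamine and silyl enol ether, sensitive to hydrolysis, and must be raised on a complete flavonol. A3 needs its own multi-step preparation. Both flavonol cores still have to be made by classical chemistry with phloroglucinol differentiation. The silyl ether needs removal as well.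
- Comparison: the route is clearly longer. The chosen plan sets against the better precedent its brevity and the fact that both heterocycles come from simple open-chain precursors in one step.

**Alternative 2:** The pyranone ring of unit 1 is cut at C3–C4 and O1–C2. Forward, the lithium enolate of the benzyloxymethyl ketone A6 (which already contains unit 2) attacks the carbonyl of the benzodioxinone A5. Acetone is lost and the freed phenoxide closes the ring on acid work-up to A4, which is identical with 22.
- Merits: the reaction type is known; ring A arrives with O5 and O7 already differentiated; no C–H bond has to be functionalised. In reliability this road is better than the chosen one, and it reaches the same compound.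
- Weak points: it builds one pyranone ring only, so unit 2 must be completed beforehand by another flavonol synthesis. A6 is an advanced ketone used against an electron-rich, peri-hindered carbonyl that is a sluggish electrophile. A5 needs selective alkylations of a phloroglucinol acid.
- Comparison: the chosen plan offers a shorter line, resorcinol-type building blocks and both rings in one operation. It pays for this with an unproven step, backed by a classical fallback.

**Alternative 3:** The pyranone ring of unit 2 is cut at C4a–C4, C4–C3 and O1–C2. Forward, the iodophenol A8, carbon monoxide and the alkyne A9 (which carries benzylated unit 1) combine under PdCl2(PPh3)2 and diethylamine to the flavone A7.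
- Merits: three bonds form in one catalytic step of a known type, and C4 comes from carbon monoxide.
- Weak points: A7 lacks the C3 oxygen of unit 2, so a further oxidation at C3 is needed in the presence of the other flavonol. The annulation is known to compete with five-membered (aurone) closure. In A8 the iodine sits between two oxygen substituents on an electron-rich ring, which slows oxidative addition to zerovalent palladium. A9 requires unit 1 to be finished first.
- Comparison: the precedent is better than for the chosen step. The chosen plan sets against it that both C3 oxygens are present from the start and both rings close together.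

Key step: step 11

Remark on the chemistry: 11, 12, 18, 19, 20 and 21 are drawn as keto forms and handled as stereoisomer mixtures. Their aldol and CH(OBn) centres are formed without control and all vanish by step 11. Compounds 1, 3, 5, 7 and 13 are assumed to be purchased.

## Route

Step 1
Reactants: 1 4-fluoro-3-hydroxybenzaldehyde
Product: 2 3-(benzyloxy)-4-fluorobenzaldehyde
Conditions: BnBr, K2CO3, DMF, rt
Reagents that add atoms: benzyl bromide, BrCc1ccccc1
Why: Williamson ether synthesis on a phenol; the aldehyde and the aryl fluoride are inert at room temperature.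

Step 2
Reactants: 2 3-(benzyloxy)-4-fluorobenzaldehyde; 3 vanillyl alcohol
Product: 4 3-(benzyloxy)-4-[4-(hydroxymethyl)-2-methoxyphenoxy]benzaldehyde
Conditions: Cs2CO3, DMSO, 80 °C
Reagents that add atoms: none
Why: SNAr of a phenoxide on a fluoride para to a formyl group; carbonate deprotonates the phenol but not the benzylic alcohol, so only the phenol oxygen is arylated.

Step 3
Reactants: 5 2-bromo-5-methoxyphenol
Product: 6 2-(benzyloxy)-1-bromo-4-methoxybenzene
Conditions: BnBr, K2CO3, acetone, reflux
Reagents that add atoms: benzyl bromide, BrCc1ccccc1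
Why: Williamson ether synthesis; the aryl bromide is untouched.

Step 4
Reactants: 6 2-(benzyloxy)-1-bromo-4-methoxybenzene; 7 2-(benzyloxy)-N-methoxy-N-methylacetamide
Product: 9 2-(benzyloxy)-1-[2-(benzyloxy)-4-methoxyphenyl]ethan-1-one, via aryllithium 8 (not isolated)
Conditions: n-BuLi, THF, −78 °C; then 7, −78 to 0 °C; 1 M HCl
Reagents that add atoms: none
Why: Bromine–lithium exchange followed by Weinreb ketone synthesis; the chelated tetrahedral adduct prevents a second addition, and the benzyl ethers tolerate the aryllithium at −78 °C.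

Step 5
Reactants: 9 2-(benzyloxy)-1-[2-(benzyloxy)-4-methoxyphenyl]ethan-1-one; 4 3-(benzyloxy)-4-[4-(hydroxymethyl)-2-methoxyphenoxy]benzaldehyde
Product: 11 2-(benzyloxy)-1-[2-(benzyloxy)-4-methoxyphenyl]-3-{3-(benzyloxy)-4-[4-(hydroxymethyl)-2-methoxyphenoxy]phenyl}-3-hydroxypropan-1-one (syn/anti mixture), via lithium enolate 10 (not isolated)
Conditions: 9 (2.3 equiv), LiN(SiMe3)2 (2.2 equiv), THF, −78 °C; then 4; AcOH, −78 °C
Reagents that add atoms: none
Why: Aldol addition of a chelated alpha-alkoxy lithium enolate to an aryl aldehyde; one equivalent of enolate is spent on the free benzylic hydroxyl and that ketone is recovered. The two new stereocentres form without control, which is harmless because step 6 and step 11 remove them.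

Step 6
Reactants: 11 aldol adduct of step 5
Product: 12 2-(benzyloxy)-1-[2-(benzyloxy)-4-methoxyphenyl]-3-[3-(benzyloxy)-4-(4-formyl-2-methoxyphenoxy)phenyl]propane-1,3-dione
Conditions: Dess–Martin periodinane (3 equiv), CH2Cl2, 0 °C to rt
Reagents that add atoms: none
Why: Dess–Martin oxidation converts the beta-hydroxy ketone into the 1,3-diketone and the benzylic primary alcohol into the aldehyde in one operation; the neutral conditions avoid retro-aldol cleavage.

Step 7
Reactants: 13 4-bromobenzene-1,3-diol
Product: 14 2,4-bis(benzyloxy)-1-bromobenzene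
Conditions: BnBr (2.3 equiv), K2CO3, DMF, 50 °C
Reagents that add atoms: benzyl bromide, BrCc1ccccc1
Why: Twofold Williamson ether synthesis.

Step 8
Reactants: 14 2,4-bis(benzyloxy)-1-bromobenzene; 7 2-(benzyloxy)-N-methoxy-N-methylacetamide
Product: 16 2-(benzyloxy)-1-[2,4-bis(benzyloxy)phenyl]ethan-1-one, via aryllithium 15 (not isolated)
Conditions: n-BuLi, THF, −78 °C; then 7, −78 to 0 °C; 1 M HCl
Reagents that add atoms: none
Why: Bromine–lithium exchange and Weinreb ketone synthesis, as in step 4.

Step 9
Reactants: 16 2-(benzyloxy)-1-[2,4-bis(benzyloxy)phenyl]ethan-1-one; 12 diketone aldehyde of step 6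
Product: 18 2-(benzyloxy)-1-[2-(benzyloxy)-4-methoxyphenyl]-3-{3-(benzyloxy)-4-[4-{2-(benzyloxy)-3-[2,4-bis(benzyloxy)phenyl]-1-hydroxy-3-oxopropyl}-2-methoxyphenoxy]phenyl}propane-1,3-dione (diastereomer mixture), via lithium enolate 17 (not isolated)
Conditions: 16 (2.4 equiv), LiN(SiMe3)2 (2.3 equiv), THF, −78 °C; then 12; AcOH, −78 °C
Reagents that add atoms: none
Why: Aldol addition; the first equivalent of enolate deprotonates the acidic 1,3-diketone, whose lithium diketonate is then inert to nucleophiles, and the second adds to the aldehyde. The new stereocentres are uncontrolled and are removed in step 10 and step 11.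

Step 10
Reactants: 18 aldol adduct of step 9
Product: 19 2-(benzyloxy)-1-[2-(benzyloxy)-4-methoxyphenyl]-3-{3-(benzyloxy)-4-[4-{2-(benzyloxy)-3-[2,4-bis(benzyloxy)phenyl]-3-oxopropanoyl}-2-methoxyphenoxy]phenyl}propane-1,3-dione
Conditions: Dess–Martin periodinane (1.5 equiv), CH2Cl2, 0 °C to rt
Reagents that add atoms: none
Why: Dess–Martin oxidation of the beta-hydroxy ketone to the second 1,3-diketone; the first diketone, with its fully substituted central carbon in the keto form, is not affected.

Step 11
Reactants: 19 bis(2-benzyloxy-1,3-diketone)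
Product: 22 3,5-bis(benzyloxy)-2-{3-(benzyloxy)-4-[2-methoxy-4-(3,5,7-tris(benzyloxy)-4-oxo-4H-chromen-2-yl)phenoxy]phenyl}-7-methoxy-4H-chromen-4-one, via unit-1 monochromone 20 (not isolated), via unit-2 monochromone 21 (not isolated)
Conditions: undivided cell, reticulated vitreous carbon anode, Pt cathode, constant current (ca. 4.5 F/mol), Cp2Fe (10 mol %), Na2CO3 (0.5 equiv), n-Bu4NBF4, THF/MeOH 5:1, 50 °C, Ar
Reagents that add atoms: none
Why: Proposed new method: carbonate converts each 2-benzyloxy-1,3-diketone into its enolate, expected to be by far the most easily oxidised group present, and anodically regenerated ferrocenium takes one electron from it in solution, so that the captodatively stabilised 1,3-dioxo radical forms away from the electrode and is not oxidised further at C3. In the rotamer that turns the benzoyl C=O toward the ortho benzyloxy group, the oxygen on the ring-B side lies beside C6–H of the 2,4-dialkoxybenzoyl ring and bonds to it, giving an 8aH-chromenyl radical with spin on C4a (next to the C4 carbonyl), C6 and C8; loss of the C8a proton to base and of a second electron to ferrocenium aromatises the chromone, while the cathode turns the released protons into H2. Each of the two pyranone rings is closed in the same mode, a 6-endo attack of the enol oxygen on the arene (closure through C3 would need a four-membered ring), first to 20 or 21 and then to 22. The closest known reaction types are the anodic dehydrogenative lactonisation of biaryl-2-carboxylic acids, the ferrocene-mediated anodic cyclisation of malonamide-type 1,3-dicarbonyl enolates onto an aryl ring through carbon, and, in polarity, the SNAr closure of 1-(2-fluorophenyl)-1,3-diketones to flavones; closure through the enol oxygen onto an unactivated ortho C–H is the new element. No stereocentre is formed, and the CH(OBn) centres of 19 disappear. Chemoselectivity for the two enolates over the aryl and benzyl ethers is secured by the low enolate potential and the mild mediator, and the chromones formed are much harder to oxidise. Site selectivity is secured by the substitution pattern: C2 of each benzoyl ring carries a benzyloxy group, so C6 is the only ortho C–H. Because C6 is meta to both alkoxy groups it gets no donor stabilisation; the closure leans on the acyl group at C4a, on the persistence of the hindered tertiary radical and on irreversible aromatisation, which is why mediated electrolysis and gentle heating are chosen.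

Step 12
Reactants: 22 hexabenzyl ether of the target
Product: 23 3,5-dihydroxy-2-{3-hydroxy-4-[2-methoxy-4-(3,5,7-trihydroxy-4-oxo-4H-chromen-2-yl)phenoxy]phenyl}-7-methoxy-4H-chromen-4-one (CNP0190193.0)
Conditions: H2 (1 atm), Pd(OH)2/C, THF/MeOH 1:1, rt
Reagents that add atoms: none
Why: Catalytic hydrogenolysis of five aryl benzyl ethers and two enol benzyl ethers; the methyl ethers, the diaryl ether and the pyranone C2=C3 bonds are not expected to react under these neutral conditions.

## Compound list

1 | 4-fluoro-3-hydroxybenzaldehyde | O=Cc1ccc(F)c(O)c1 | starting material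
2 | 3-(benzyloxy)-4-fluorobenzaldehyde | O=Cc1ccc(F)c(OCc2ccccc2)c1 | intermediate
3 | vanillyl alcohol, 4-(hydroxymethyl)-2-methoxyphenol | COc1cc(CO)ccc1O | starting material
4 | 3-(benzyloxy)-4-[4-(hydroxymethyl)-2-methoxyphenoxy]benzaldehyde | O=Cc1ccc(Oc2ccc(CO)cc2OC)c(OCc2ccccc2)c1 | intermediate
5 | 2-bromo-5-methoxyphenol | COc1ccc(Br)c(O)c1 | starting material
6 | 2-(benzyloxy)-1-bromo-4-methoxybenzene | COc1ccc(Br)c(OCc2ccccc2)c1 | intermediate
7 | 2-(benzyloxy)-N-methoxy-N-methylacetamide | CON(C)C(=O)COCc1ccccc1 | starting material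
8 | [2-(benzyloxy)-4-methoxyphenyl]lithium | [Li]c1ccc(OC)cc1OCc1ccccc1 | intermediate
9 | 2-(benzyloxy)-1-[2-(benzyloxy)-4-methoxyphenyl]ethan-1-one | COc1ccc(C(=O)COCc2ccccc2)c(OCc2ccccc2)c1 | intermediate
10 | lithium (Z)-enolate of 9 | [Li]O/C(=C\OCc1ccccc1)c1ccc(OC)cc1OCc1ccccc1 | intermediate
11 | 2-(benzyloxy)-1-[2-(benzyloxy)-4-methoxyphenyl]-3-{3-(benzyloxy)-4-[4-(hydroxymethyl)-2-methoxyphenoxy]phenyl}-3-hydroxypropan-1-one (syn/anti mixture, racemic) | COc1ccc(C(=O)C(OCc2ccccc2)C(O)c2ccc(Oc3ccc(CO)cc3OC)c(OCc3ccccc3)c2)c(OCc2ccccc2)c1 | intermediate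
12 | 2-(benzyloxy)-1-[2-(benzyloxy)-4-methoxyphenyl]-3-[3-(benzyloxy)-4-(4-formyl-2-methoxyphenoxy)phenyl]propane-1,3-dione (keto form, racemic) | COc1ccc(C(=O)C(OCc2ccccc2)C(=O)c2ccc(Oc3ccc(C=O)cc3OC)c(OCc3ccccc3)c2)c(OCc2ccccc2)c1 | intermediate
13 | 4-bromobenzene-1,3-diol | Oc1ccc(Br)c(O)c1 | starting material
14 | 2,4-bis(benzyloxy)-1-bromobenzene | Brc1ccc(OCc2ccccc2)cc1OCc1ccccc1 | intermediate
15 | [2,4-bis(benzyloxy)phenyl]lithium | [Li]c1ccc(OCc2ccccc2)cc1OCc1ccccc1 | intermediate
16 | 2-(benzyloxy)-1-[2,4-bis(benzyloxy)phenyl]ethan-1-one | O=C(COCc1ccccc1)c1ccc(OCc2ccccc2)cc1OCc1ccccc1 | intermediate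
17 | lithium (Z)-enolate of 16 | [Li]O/C(=C\OCc1ccccc1)c1ccc(OCc2ccccc2)cc1OCc1ccccc1 | intermediate
18 | 2-(benzyloxy)-1-[2-(benzyloxy)-4-methoxyphenyl]-3-{3-(benzyloxy)-4-[4-{2-(benzyloxy)-3-[2,4-bis(benzyloxy)phenyl]-1-hydroxy-3-oxopropyl}-2-methoxyphenoxy]phenyl}propane-1,3-dione (diastereomer mixture) | COc1ccc(C(=O)C(OCc2ccccc2)C(=O)c2ccc(Oc3ccc(C(O)C(OCc4ccccc4)C(=O)c4ccc(OCc5ccccc5)cc4OCc4ccccc4)cc3OC)c(OCc3ccccc3)c2)c(OCc2ccccc2)c1 | intermediate
19 | 2-(benzyloxy)-1-[2-(benzyloxy)-4-methoxyphenyl]-3-{3-(benzyloxy)-4-[4-{2-(benzyloxy)-3-[2,4-bis(benzyloxy)phenyl]-3-oxopropanoyl}-2-methoxyphenoxy]phenyl}propane-1,3-dione (keto form, mixture at the two CH(OBn) centres) | COc1ccc(C(=O)C(OCc2ccccc2)C(=O)c2ccc(Oc3ccc(C(=O)C(OCc4ccccc4)C(=O)c4ccc(OCc5ccccc5)cc4OCc4ccccc4)cc3OC)c(OCc3ccccc3)c2)c(OCc2ccccc2)c1 | intermediate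
20 | 3,5-bis(benzyloxy)-2-{3-(benzyloxy)-4-[4-{2-(benzyloxy)-3-[2,4-bis(benzyloxy)phenyl]-3-oxopropanoyl}-2-methoxyphenoxy]phenyl}-7-methoxy-4H-chromen-4-one (unit 1 closed) | COc1cc(OCc2ccccc2)c2c(=O)c(OCc3ccccc3)c(-c3ccc(Oc4ccc(C(=O)C(OCc5ccccc5)C(=O)c5ccc(OCc6ccccc6)cc5OCc5ccccc5)cc4OC)c(OCc4ccccc4)c3)oc2c1 | intermediate
21 | 3,5,7-tris(benzyloxy)-2-{4-[2-(benzyloxy)-4-{2-(benzyloxy)-3-[2-(benzyloxy)-4-methoxyphenyl]-3-oxopropanoyl}phenoxy]-3-methoxyphenyl}-4H-chromen-4-one (unit 2 closed) | COc1ccc(C(=O)C(OCc2ccccc2)C(=O)c2ccc(Oc3ccc(-c4oc5cc(OCc6ccccc6)cc(OCc6ccccc6)c5c(=O)c4OCc4ccccc4)cc3OC)c(OCc3ccccc3)c2)c(OCc2ccccc2)c1 | intermediate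
22 | 3,5-bis(benzyloxy)-2-{3-(benzyloxy)-4-[2-methoxy-4-(3,5,7-tris(benzyloxy)-4-oxo-4H-chromen-2-yl)phenoxy]phenyl}-7-methoxy-4H-chromen-4-one (hexabenzyl ether of the target) | COc1cc(OCc2ccccc2)c2c(=O)c(OCc3ccccc3)c(-c3ccc(Oc4ccc(-c5oc6cc(OCc7ccccc7)cc(OCc7ccccc7)c6c(=O)c5OCc5ccccc5)cc4OC)c(OCc4ccccc4)c3)oc2c1 | intermediate
23 | 3,5-dihydroxy-2-{3-hydroxy-4-[2-methoxy-4-(3,5,7-trihydroxy-4-oxo-4H-chromen-2-yl)phenoxy]phenyl}-7-methoxy-4H-chromen-4-one (CNP0190193.0) | COc1cc(O)c2c(=O)c(O)c(-c3ccc(Oc4ccc(-c5oc6cc(O)cc(O)c6c(=O)c5O)cc4OC)c(O)c3)oc2c1 | target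

## Step count and least certain steps

Total: 12 steps. Longest linear sequence: 8 steps (steps 1, 2, 5, 6, 9, 10, 11, 12). The branch through steps 3 and 4 is equally long, and the branch through steps 7 and 8 is shorter.

**Step 11 (key step, new method).** Several processes can defeat the closure.
- The stabilised enolate radical may fail to bond through oxygen to a carbon that is meta to both donors. It may instead be oxidised a second time at C3 and trapped by methanol, take a hydrogen atom from a neighbouring benzyloxy CH2 (oxidative loss of a benzyl group), or couple with itself.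
- Ipso closure at the alkoxy-bearing or the acyl-bearing ring carbon may divert material.
- The warm basic methanol may cleave the diketone by retro-Claisen attack.
- The electrolysis may stall after one closure.

Fallback by known chemistry, setting out from 4 and returning at 23:
- Monobenzylation of commercial 2',6'-dihydroxy-4'-methoxyacetophenone (BnBr, K2CO3) gives 1-[2-(benzyloxy)-6-hydroxy-4-methoxyphenyl]ethan-1-one F1.
- Claisen–Schmidt condensation of F1 with 4 (KOH, EtOH/THF) gives the hydroxymethyl 2'-hydroxychalcone F2.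
- MnO2 oxidises the benzylic alcohol to give the formyl chalcone F3.
- A second Claisen–Schmidt condensation with 1-[2,4-bis(benzyloxy)-6-hydroxyphenyl]ethan-1-one F4 (from 2',4',6'-trihydroxyacetophenone and BnBr) gives the bis-chalcone F5.
- Catalytic I2 in DMSO at 120 °C closes both pyranone rings by oxidative cyclisation to the bis-flavone F6.
- Dimethyldioxirane epoxidises both C2=C3 bonds, and acid-catalysed opening gives the bis-flavonol tetrabenzyl ether F7.
- Hydrogenolysis over Pd(OH)2/C gives 23.

**Step 9.** The second aldol is run on a substrate with an acidic diketone. The lithium diketonate of 12 may aggregate or precipitate at −78 °C so that addition to the aldehyde is incomplete, or proton exchange may return ketone and leave aldehyde. The fallback sets out from 11 and returns at 19, and postpones all ketone formation: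
- TEMPO with PhI(OAc)2 oxidises only the primary benzylic alcohol of 11 to the hydroxy aldehyde F8.
- Addition of enolate 17 (one extra equivalent for the free hydroxyl) gives the bis-aldol F9.
- Twofold Dess–Martin oxidation gives 19.

**Step 2.** At 80 °C the phenoxide of vanillyl alcohol may lose hydroxide to a quinone methide and self-condense in competition with the SNAr reaction. The fallback sets out from 2 and returns at 4:
- SNAr of 2 with methyl vanillate (K2CO3, DMF, 100 °C) gives methyl 4-[2-(benzyloxy)-4-formylphenoxy]-3-methoxybenzoate F10.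
- Acetalisation with ethylene glycol (TsOH, toluene, water removal) gives the dioxolane ester F11.
- LiAlH4 reduction gives the dioxolane alcohol F12.
- Aqueous HCl in THF releases the aldehyde and gives 4.

**Step 12.** Hydrogenolysis of six benzyl ethers may stop short because partly debenzylated intermediates precipitate or bind the catalyst, or prolonged exposure may begin to saturate a pyranone C2=C3 bond. The fallback sets out from 22 and returns at 23 without a new compound: BCl3 with pentamethylbenzene as cation scavenger in CH2Cl2 at −78 °C. At that temperature the aryl methyl ethers are expected to survive.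

## Further compounds

F1 | step 11 | 1-[2-(benzyloxy)-6-hydroxy-4-methoxyphenyl]ethan-1-one | CC(=O)c1c(O)cc(OC)cc1OCc1ccccc1
F2 | step 11 | (E)-1-[2-(benzyloxy)-6-hydroxy-4-methoxyphenyl]-3-{3-(benzyloxy)-4-[4-(hydroxymethyl)-2-methoxyphenoxy]phenyl}prop-2-en-1-one | COc1cc(O)c(C(=O)/C=C/c2ccc(Oc3ccc(CO)cc3OC)c(OCc3ccccc3)c2)c(OCc2ccccc2)c1
F3 | step 11 | 4-{2-(benzyloxy)-4-[(E)-3-[2-(benzyloxy)-6-hydroxy-4-methoxyphenyl]-3-oxoprop-1-en-1-yl]phenoxy}-3-methoxybenzaldehyde | COc1cc(O)c(C(=O)/C=C/c2ccc(Oc3ccc(C=O)cc3OC)c(OCc3ccccc3)c2)c(OCc2ccccc2)c1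
F4 | step 11 | 1-[2,4-bis(benzyloxy)-6-hydroxyphenyl]ethan-1-one | CC(=O)c1c(O)cc(OCc2ccccc2)cc1OCc1ccccc1
F5 | step 11 | (E)-1-[2-(benzyloxy)-6-hydroxy-4-methoxyphenyl]-3-{3-(benzyloxy)-4-[4-{(E)-3-[2,4-bis(benzyloxy)-6-hydroxyphenyl]-3-oxoprop-1-en-1-yl}-2-methoxyphenoxy]phenyl}prop-2-en-1-one | COc1cc(O)c(C(=O)/C=C/c2ccc(Oc3ccc(/C=C/C(=O)c4c(O)cc(OCc5ccccc5)cc4OCc4ccccc4)cc3OC)c(OCc3ccccc3)c2)c(OCc2ccccc2)c1
F6 | step 11 | 5-(benzyloxy)-2-{3-(benzyloxy)-4-[4-(5,7-bis(benzyloxy)-4-oxo-4H-chromen-2-yl)-2-methoxyphenoxy]phenyl}-7-methoxy-4H-chromen-4-one | COc1cc(OCc2ccccc2)c2c(=O)cc(-c3ccc(Oc4ccc(-c5cc(=O)c6c(OCc7ccccc7)cc(OCc7ccccc7)cc6o5)cc4OC)c(OCc4ccccc4)c3)oc2c1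
F7 | step 11 | 5-(benzyloxy)-2-{3-(benzyloxy)-4-[4-(5,7-bis(benzyloxy)-3-hydroxy-4-oxo-4H-chromen-2-yl)-2-methoxyphenoxy]phenyl}-3-hydroxy-7-methoxy-4H-chromen-4-one | COc1cc(OCc2ccccc2)c2c(=O)c(O)c(-c3ccc(Oc4ccc(-c5oc6cc(OCc7ccccc7)cc(OCc7ccccc7)c6c(=O)c5O)cc4OC)c(OCc4ccccc4)c3)oc2c1
F8 | step 9 | 2-(benzyloxy)-1-[2-(benzyloxy)-4-methoxyphenyl]-3-[3-(benzyloxy)-4-(4-formyl-2-methoxyphenoxy)phenyl]-3-hydroxypropan-1-one (diastereomer mixture) | COc1ccc(C(=O)C(OCc2ccccc2)C(O)c2ccc(Oc3ccc(C=O)cc3OC)c(OCc3ccccc3)c2)c(OCc2ccccc2)c1
F9 | step 9 | 2-(benzyloxy)-1-[2-(benzyloxy)-4-methoxyphenyl]-3-{3-(benzyloxy)-4-[4-{2-(benzyloxy)-3-[2,4-bis(benzyloxy)phenyl]-1-hydroxy-3-oxopropyl}-2-methoxyphenoxy]phenyl}-3-hydroxypropan-1-one (diastereomer mixture) | COc1ccc(C(=O)C(OCc2ccccc2)C(O)c2ccc(Oc3ccc(C(O)C(OCc4ccccc4)C(=O)c4ccc(OCc5ccccc5)cc4OCc4ccccc4)cc3OC)c(OCc3ccccc3)c2)c(OCc2ccccc2)c1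
F10 | step 2 | methyl 4-[2-(benzyloxy)-4-formylphenoxy]-3-methoxybenzoate | COC(=O)c1ccc(Oc2ccc(C=O)cc2OCc2ccccc2)c(OC)c1
F11 | step 2 | methyl 4-[2-(benzyloxy)-4-(1,3-dioxolan-2-yl)phenoxy]-3-methoxybenzoate | COC(=O)c1ccc(Oc2ccc(C3OCCO3)cc2OCc2ccccc2)c(OC)c1
F12 | step 2 | {4-[2-(benzyloxy)-4-(1,3-dioxolan-2-yl)phenoxy]-3-methoxyphenyl}methanol | OCc1ccc(Oc2ccc(C3OCCO3)cc2OCc2ccccc2)c(OC)c1
F0 | step 12 | none | none
A1 | alternative 1 | 3,5-bis(benzyloxy)-2-{3-[(tert-butyldimethylsilyl)oxy]-4-[2-methoxy-4-(3,5,7-tris(benzyloxy)-4-oxo-4H-chromen-2-yl)phenoxy]phenyl}-7-methoxy-4H-chromen-4-one | COc1cc(OCc2ccccc2)c2c(=O)c(OCc3ccccc3)c(-c3ccc(Oc4ccc(-c5oc6cc(OCc7ccccc7)cc(OCc7ccccc7)c6c(=O)c5OCc5ccccc5)cc4OC)c(O[Si](C)(C)C(C)(C)C)c3)oc2c1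
A2 | alternative 1 | 3,5,7-tris(benzyloxy)-2-[4-({(1Z)-3-[(tert-butyldimethylsilyl)oxy]-1-(dimethylamino)buta-1,3-dien-2-yl}oxy)-3-methoxyphenyl]-4H-chromen-4-one | CN(C)/C=C(\Oc1ccc(cc1OC)-c1oc2cc(OCc3ccccc3)cc(OCc3ccccc3)c2c(=O)c1OCc1ccccc1)C(=C)O[Si](C)(C)C(C)(C)C
A3 | alternative 1 | 3,5-bis(benzyloxy)-7-methoxy-2-[(E)-2-nitroethenyl]-4H-chromen-4-one | COc1cc(OCc2ccccc2)c2c(=O)c(OCc3ccccc3)c(/C=C/[N+](=O)[O-])oc2c1
A4 | alternative 2 | hexabenzyl ether of the target, identical with 22 | COc1cc(OCc2ccccc2)c2c(=O)c(OCc3ccccc3)c(-c3ccc(Oc4ccc(-c5oc6cc(OCc7ccccc7)cc(OCc7ccccc7)c6c(=O)c5OCc5ccccc5)cc4OC)c(OCc4ccccc4)c3)oc2c1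
A5 | alternative 2 | 5-(benzyloxy)-7-methoxy-2,2-dimethyl-4H-1,3-benzodioxin-4-one | COc1cc(OCc2ccccc2)c2C(=O)OC(C)(C)Oc2c1
A6 | alternative 2 | 2-(benzyloxy)-1-{3-(benzyloxy)-4-[2-methoxy-4-(3,5,7-tris(benzyloxy)-4-oxo-4H-chromen-2-yl)phenoxy]phenyl}ethan-1-one | O=C(COCc1ccccc1)c1ccc(Oc2ccc(cc2OC)-c2oc3cc(OCc4ccccc4)cc(OCc4ccccc4)c3c(=O)c2OCc2ccccc2)c(OCc2ccccc2)c1
A7 | alternative 3 | 3,5-bis(benzyloxy)-2-{3-(benzyloxy)-4-[4-(5,7-bis(benzyloxy)-4-oxo-4H-chromen-2-yl)-2-methoxyphenoxy]phenyl}-7-methoxy-4H-chromen-4-one | COc1cc(OCc2ccccc2)c2c(=O)c(OCc3ccccc3)c(-c3ccc(Oc4ccc(-c5cc(=O)c6c(OCc7ccccc7)cc(OCc7ccccc7)cc6o5)cc4OC)c(OCc4ccccc4)c3)oc2c1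
A8 | alternative 3 | 3,5-bis(benzyloxy)-2-iodophenol | Oc1cc(OCc2ccccc2)cc(OCc2ccccc2)c1I
A9 | alternative 3 | 3,5-bis(benzyloxy)-2-[3-(benzyloxy)-4-(4-ethynyl-2-methoxyphenoxy)phenyl]-7-methoxy-4H-chromen-4-one | C#Cc1ccc(Oc2ccc(cc2OCc2ccccc2)-c2oc3cc(OC)cc(OCc4ccccc4)c3c(=O)c2OCc2ccccc2)c(OC)c1
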